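The synthesis rests on cutting the bond between the methine carbon that bridges the two 2-aminoimidazole rings and the adjacent CH2 of its aminoethyl arm. The methine is bonded to C4(5) of both rings and is therefore a latent azafulvenium cation. That CH2 lies β to the amide nitrogen, which makes it the nucleophilic carbon of an N-vinyl amide. In one operation a chiral phosphoric acid ionises a racemic bis(heteroaryl)carbinol, funnels both enantiomers through one planar cation and joins it face-selectively to N-vinyl-4,5-dibromopyrrole-2-carboxamide. In the carbinol both 2-aminoimidazoles are masked as imidazo[1,2-a]pyrimidines and the (E)-allyl amide arm is already in place; hydrazine unmasks at the end.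

Key step: step 7

Assumption 1: the N–H tautomers of each 2-aminoimidazole interconvert rapidly, so the tautomer released in step 8 and the one drawn for the target are the same compound.
Assumption 2: the sense of induction of the new catalytic step cannot be derived safely by analogy. Both enantiomers of TRIP are equally available, and the first experiment shows which one gives (S)-17.

Step 1
Reactants: 1 4,5-dibromo-1H-pyrrole-2-carboxylic acid
Product: 2 4,5-dibromo-1H-pyrrole-2-carbonyl chloride
Conditions: (COCl)2, DMF (cat.), CH2Cl2, 0 °C → rt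
Reagents that add atoms: oxalyl chloride, ClC(=O)C(=O)Cl
Why: Standard acid chloride formation through the catalytic chloroiminium species, to which the electron-poor dibromopyrrole ring and its N–H are inert.

Step 2
Reactants: 2 4,5-dibromo-1H-pyrrole-2-carbonyl chloride; 3 N-vinylformamide
Product: 5 4,5-dibromo-N-vinyl-1H-pyrrole-2-carboxamide, via 4,5-dibromo-N-formyl-N-vinyl-1H-pyrrole-2-carboxamide 4 (not isolated)
Conditions: Et3N, DMAP (cat.), THF, 0 °C → rt; then aq NaOH, 0 °C
Reagents that add atoms: none
Why: N-Acylation of the secondary formamide followed by chemoselective imide cleavage at the more electrophilic, less hindered formyl carbonyl, the known use of N-vinylformamide as a vinylamine equivalent, should give the secondary enamide with the vinyl group intact.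

Step 3
Reactants: 6 2,2,2-trichloro-1-(4,5-dibromo-1H-pyrrol-2-yl)ethan-1-one; 7 allylamine
Product: 8 N-allyl-4,5-dibromo-1H-pyrrole-2-carboxamide
Conditions: MeCN, rt
Reagents that add atoms: none
Why: Haloform-type aminolysis of a trichloromethyl ketone expels trichloromethanide under neutral conditions and therefore needs no protection of the pyrrole N–H.

Step 4
Reactants: 9 imidazo[1,2-a]pyrimidine-2-carbaldehyde
Product: 10 3-iodoimidazo[1,2-a]pyrimidine-2-carbaldehyde
Conditions: NIS, MeCN, rt → 50 °C
Reagents that add atoms: N-iodosuccinimide, O=C1CCC(=O)N1I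
Why: Electrophilic aromatic iodination should take place at C3, the enamine-like and only free carbon of the five-membered ring, even with the formyl group at C2.

Step 5
Reactants: 10 3-iodoimidazo[1,2-a]pyrimidine-2-carbaldehyde; 8 N-allyl-4,5-dibromo-1H-pyrrole-2-carboxamide
Product: 11 4,5-dibromo-N-[(E)-3-(2-formylimidazo[1,2-a]pyrimidin-3-yl)allyl]-1H-pyrrole-2-carboxamide
Conditions: Pd(OAc)2 (5 mol %), n-Bu4NCl, NaHCO3, DMF, 50 °C
Reagents that add atoms: none
Why: Mizoroki–Heck reaction in which, under ligand-free chloride-promoted conditions at moderate temperature, only the C–I bond should undergo oxidative addition while both C–Br bonds stay intact, insertion places the heteroaryl group on the terminal alkene carbon, and syn β-hydride elimination towards conjugation sets the E geometry.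

Step 6
Reactants: 12 3-bromoimidazo[1,2-a]pyrimidine; 11 4,5-dibromo-N-[(E)-3-(2-formylimidazo[1,2-a]pyrimidin-3-yl)allyl]-1H-pyrrole-2-carboxamide
Product: 14 (±)-4,5-dibromo-N-[(E)-3-{2-[hydroxy(imidazo[1,2-a]pyrimidin-3-yl)methyl]imidazo[1,2-a]pyrimidin-3-yl}allyl]-1H-pyrrole-2-carboxamide, via imidazo[1,2-a]pyrimidin-3-ylmagnesium chloride 13 (not isolated)
Conditions: 12 (3.3 equiv), i-PrMgCl·LiCl, THF, −30 °C; then 11, −30 → 0 °C; aq NH4Cl
Reagents that add atoms: none
Why: Bromine–magnesium exchange with the turbo-Grignard reagent and 1,2-addition to the aldehyde, in which two sacrificial equivalents of 13 deprotonate the pyrrole and amide N–H groups, the resulting anions shield the C–Br bonds from exchange, and the carbinol centre is deliberately left racemic because step 7 erases it.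

Step 7
Reactants: 14 (±)-bis(heteroaryl)carbinol; 5 4,5-dibromo-N-vinyl-1H-pyrrole-2-carboxamide
Product: 17 4,5-dibromo-N-[(E)-3-{2-[(1S)-3-(4,5-dibromo-1H-pyrrole-2-carboxamido)-1-(imidazo[1,2-a]pyrimidin-3-yl)propyl]imidazo[1,2-a]pyrimidin-3-yl}allyl]-1H-pyrrole-2-carboxamide, via bis(heteroaryl)methylium (azafulvenium-type) cation 15 (not isolated), via (S)-N-acylimine 16 (not isolated)
Conditions: TRIP (10 mol %; enantiomer chosen for (S)-17), CH2Cl2, 30 °C, 5 added slowly; then Et3SiH, TFA, 0 °C
Reagents that add atoms: none
Why: Proposed new method: the phosphoric acid protonates the hydroxyl group of rac-14 and water leaves because the imidazo[1,2-a]pyrimidin-3-yl ring feeds the N4 lone pair through C8a=N1 and C2=C3 into the exocyclic carbon, so both enantiomers collapse to the same planar, achiral cation 15, held as a contact ion pair by the chiral phosphate (enantioconvergent SN1). The phosphoryl oxygen at the same time accepts the N–H hydrogen bond of enamide 5, whose terminal =CH2 (β to nitrogen) attacks the cationic carbon in an aza-ene-type transition state and returns its proton to the catalyst to give N-acylimine 16, which Et3SiH/TFA then reduces through its N-acyliminium form (ionic hydrogenation) in the same flask. The closest known reaction type is the chiral-phosphoric-acid-catalysed dehydrative alkylation of secondary enamides with aryl(indol-3-yl)methanols; new here are the weakly basic, N–H-free imidazopyrimidine donor and the unsubstituted N-vinyl amide. No ring is closed. The single new stereocentre is set by the catalyst: peri strain with C5–H of the donor ring should allow only one geometry about the exocyclic C–C3 bond, the 3-alkenyl group twists the second ring out of plane, the amidopyrrole N–H pair of the side arm offers the phosphate a second anchor, and the 2,4,6-triisopropylphenyl walls should leave one face open to the bound enamide. The step needs attack at the exocyclic carbon rather than at the far alkene carbon of the pentadienyl-type cation (only the former restores both aromatic rings), C- over N/O-alkylation (the latter are reversible under acid), no capture by the side-arm amide (the E-alkene keeps it out of reach) and a single addition (slow addition of 5 keeps 16 from meeting a second enamide).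

Step 8
Reactants: 17 (S)-bis(imidazo[1,2-a]pyrimidine) bis-amide
Product: 18 N-[(E)-3-{2-amino-5-[(1S)-1-(2-amino-1H-imidazol-5-yl)-3-(4,5-dibromo-1H-pyrrole-2-carboxamido)propyl]-1H-imidazol-4-yl}allyl]-4,5-dibromo-1H-pyrrole-2-carboxamide (target)
Conditions: N2H4·H2O (excess), EtOH, 90 °C, sealed tube, Ar
Reagents that add atoms: none
Why: Known hydrazinolysis of imidazo[1,2-a]pyrimidines, in which hydrazine adds to C5/C7 of each pyrimidine ring, opens it and leaves with C5–C6–C7 as pyrazole so that N4 remains as ring N–H and N8 as the 2-amino group, while the secondary amides, the C–Br bonds, the E-alkene (air excluded to avoid diimide) and the non-acidic methine stereocentre should not be affected.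

Compound list
1 | 4,5-dibromo-1H-pyrrole-2-carboxylic acid | O=C(O)c1cc(Br)c(Br)[nH]1 | starting material
2 | 4,5-dibromo-1H-pyrrole-2-carbonyl chloride | O=C(Cl)c1cc(Br)c(Br)[nH]1 | intermediate
3 | N-vinylformamide | C=CNC=O | starting material
4 | 4,5-dibromo-N-formyl-N-vinyl-1H-pyrrole-2-carboxamide | C=CN(C=O)C(=O)c1cc(Br)c(Br)[nH]1 | intermediate
5 | 4,5-dibromo-N-vinyl-1H-pyrrole-2-carboxamide | C=CNC(=O)c1cc(Br)c(Br)[nH]1 | intermediate
6 | 2,2,2-trichloro-1-(4,5-dibromo-1H-pyrrol-2-yl)ethan-1-one | O=C(c1cc(Br)c(Br)[nH]1)C(Cl)(Cl)Cl | starting material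
7 | allylamine | C=CCN | starting material
8 | N-allyl-4,5-dibromo-1H-pyrrole-2-carboxamide | C=CCNC(=O)c1cc(Br)c(Br)[nH]1 | intermediate
9 | imidazo[1,2-a]pyrimidine-2-carbaldehyde | O=Cc1cn2cccnc2n1 | starting material
10 | 3-iodoimidazo[1,2-a]pyrimidine-2-carbaldehyde | O=Cc1nc2ncccn2c1I | intermediate
11 | 4,5-dibromo-N-[(E)-3-(2-formylimidazo[1,2-a]pyrimidin-3-yl)allyl]-1H-pyrrole-2-carboxamide | O=Cc1nc2ncccn2c1/C=C/CNC(=O)c1cc(Br)c(Br)[nH]1 | intermediate
12 | 3-bromoimidazo[1,2-a]pyrimidine | Brc1cnc2ncccn12 | starting material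
13 | imidazo[1,2-a]pyrimidin-3-ylmagnesium chloride | Cl[Mg]c1cnc2ncccn12 | intermediate
14 | (±)-4,5-dibromo-N-[(E)-3-{2-[hydroxy(imidazo[1,2-a]pyrimidin-3-yl)methyl]imidazo[1,2-a]pyrimidin-3-yl}allyl]-1H-pyrrole-2-carboxamide (racemic at the carbinol carbon) | OC(c1cnc2ncccn12)c1nc2ncccn2c1/C=C/CNC(=O)c1cc(Br)c(Br)[nH]1 | intermediate
15 | {3-[(E)-3-(4,5-dibromo-1H-pyrrole-2-carboxamido)prop-1-enyl]imidazo[1,2-a]pyrimidin-2-yl}(imidazo[1,2-a]pyrimidin-3-yl)methylium (phosphate ion pair) | [CH+](c1cnc2ncccn12)c1nc2ncccn2c1/C=C/CNC(=O)c1cc(Br)c(Br)[nH]1 | intermediate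
16 | 4,5-dibromo-N-[(1E,3S)-3-{3-[(E)-3-(4,5-dibromo-1H-pyrrole-2-carboxamido)prop-1-enyl]imidazo[1,2-a]pyrimidin-2-yl}-3-(imidazo[1,2-a]pyrimidin-3-yl)propylidene]-1H-pyrrole-2-carboxamide | c1cnc2ncc([C@H](C/C=N/C(=O)c3cc(Br)c(Br)[nH]3)c3nc4ncccn4c3/C=C/CNC(=O)c3cc(Br)c(Br)[nH]3)n2c1 | intermediate
17 | 4,5-dibromo-N-[(E)-3-{2-[(1S)-3-(4,5-dibromo-1H-pyrrole-2-carboxamido)-1-(imidazo[1,2-a]pyrimidin-3-yl)propyl]imidazo[1,2-a]pyrimidin-3-yl}allyl]-1H-pyrrole-2-carboxamide | c1cnc2ncc([C@H](CCNC(=O)c3cc(Br)c(Br)[nH]3)c3nc4ncccn4c3/C=C/CNC(=O)c3cc(Br)c(Br)[nH]3)n2c1 | intermediate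
18 | N-[(E)-3-{2-amino-5-[(1S)-1-(2-amino-1H-imidazol-5-yl)-3-(4,5-dibromo-1H-pyrrole-2-carboxamido)propyl]-1H-imidazol-4-yl}allyl]-4,5-dibromo-1H-pyrrole-2-carboxamide | Nc1ncc([C@H](CCNC(=O)c2cc(Br)c(Br)[nH]2)c2[nH]c(N)nc2/C=C/CNC(=O)c2cc(Br)c(Br)[nH]2)[nH]1 | target

Total step count: 8
Longest linear sequence: 5 steps (9 → 10 → 11 → 14 → 17 → 18; the branch 6 → 8 → 11 is equally long)

Steps most likely to fail

1. Step 7 (key step).
- **Slow ionisation:** the acid may be parked on the ring nitrogens.
- **Poor facial selectivity:** the cation offers the phosphate no N–H anchor of its own.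
- **Erosion of enantiopurity:** C–C bond formation may be reversible before reduction. The excess TFA of the second stage protonates both ring systems and should shut this path.
- **Side reactions:** the pentadienyl-type cation may close electrocyclically onto its own alkene, and the enamide may self-condense.
- **Fallback with known chemistry:** it sets out from carbinol 14 and returns at 17.
  - MnO2 oxidation should give the bis(heteroaryl) ketone F1.
  - Horner–Wadsworth–Emmons olefination with diethyl cyanomethylphosphonate (NaH in excess, THF) makes the same carbon–carbon connection as a double bond. It gives the (Z)-acrylonitrile F2 and the (E)-acrylonitrile F3, which are separated by chromatography.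
  - Copper hydride conjugate reduction (Cu(OAc)2, Josiphos ligand, PMHS, t-BuOH) is a known reaction of 3,3-diarylacrylonitriles. It reads the face from the alkene geometry and not from the difference between the two heteroaryl groups. Each isomer, with the appropriate ligand enantiomer, should give the (S)-nitrile F4.
  - DIBAL-H (excess, CH2Cl2, −78 °C) and hydrolysis give the (S)-aldehyde F5.
  - Reductive amidation with commercial 4,5-dibromo-1H-pyrrole-2-carboxamide (Et3SiH, TFA) passes through the protonated form of 16 and rejoins the route at 17.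

2. Step 5.
- **What may go wrong:** discrimination between C–I and C–Br in the oxidative addition may be lost. β-Hydride elimination towards nitrogen may move the double bond into the enamide position, and the alkene geometry may erode.
- **Fallback:** it sets out from 6 and 10 and returns at 11.
  - Radical hydrostannylation of propargylamine (Bu3SnH, AIBN) gives (E)-3-(tributylstannyl)prop-2-en-1-amine F6.
  - Acylation of F6 with 6 gives the (E)-stannylallyl amide F7.
  - Stille coupling of F7 with 10 (Pd2(dba)3, AsPh3, CuI, DMF, rt) transfers a vinyl unit whose position and geometry are already fixed. At room temperature it should leave the C–Br bonds alone, giving 11.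

3. Step 6.
- **What may go wrong:** the doubly deprotonated aldehyde may precipitate. The organomagnesium reagent may attack a pyrimidine ring, or bromine–magnesium exchange may occur at the pyrrole.
- **Fallback:** it sets out from 10 and returns at 14, with the order of the two bond formations inverted.
  - Reagent 13 (1.1 equiv, −78 °C) is added to the N–H-free iodo aldehyde 10 to give the iodo carbinol F8.
  - The Heck reaction with 8 under the conditions of step 5 then installs the side arm and gives 14.

Further compounds
F1 | step 7 | 4,5-dibromo-N-[(E)-3-{2-(imidazo[1,2-a]pyrimidine-3-carbonyl)imidazo[1,2-a]pyrimidin-3-yl}allyl]-1H-pyrrole-2-carboxamide | O=C(c1cnc2ncccn12)c1nc2ncccn2c1/C=C/CNC(=O)c1cc(Br)c(Br)[nH]1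
F2 | step 7 | 4,5-dibromo-N-[(E)-3-{2-[(Z)-2-cyano-1-(imidazo[1,2-a]pyrimidin-3-yl)vinyl]imidazo[1,2-a]pyrimidin-3-yl}allyl]-1H-pyrrole-2-carboxamide | N#C/C=C(/c1cnc2ncccn12)c1nc2ncccn2c1/C=C/CNC(=O)c1cc(Br)c(Br)[nH]1
F3 | step 7 | 4,5-dibromo-N-[(E)-3-{2-[(E)-2-cyano-1-(imidazo[1,2-a]pyrimidin-3-yl)vinyl]imidazo[1,2-a]pyrimidin-3-yl}allyl]-1H-pyrrole-2-carboxamide | N#C/C=C(\c1cnc2ncccn12)c1nc2ncccn2c1/C=C/CNC(=O)c1cc(Br)c(Br)[nH]1
F4 | step 7 | 4,5-dibromo-N-[(E)-3-{2-[(1S)-2-cyano-1-(imidazo[1,2-a]pyrimidin-3-yl)ethyl]imidazo[1,2-a]pyrimidin-3-yl}allyl]-1H-pyrrole-2-carboxamide | c1cnc2ncc([C@H](CC#N)c3nc4ncccn4c3/C=C/CNC(=O)c3cc(Br)c(Br)[nH]3)n2c1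
F5 | step 7 | 4,5-dibromo-N-[(E)-3-{2-[(1S)-1-(imidazo[1,2-a]pyrimidin-3-yl)-3-oxopropyl]imidazo[1,2-a]pyrimidin-3-yl}allyl]-1H-pyrrole-2-carboxamide | c1cnc2ncc([C@H](CC=O)c3nc4ncccn4c3/C=C/CNC(=O)c3cc(Br)c(Br)[nH]3)n2c1
F6 | step 5 | (E)-3-(tributylstannyl)prop-2-en-1-amine | NC/C=C/[Sn](CCCC)(CCCC)CCCC
F7 | step 5 | 4,5-dibromo-N-[(E)-3-(tributylstannyl)allyl]-1H-pyrrole-2-carboxamide | O=C(NC/C=C/[Sn](CCCC)(CCCC)CCCC)c1cc(Br)c(Br)[nH]1
F8 | step 6 | (±)-(imidazo[1,2-a]pyrimidin-3-yl)(3-iodoimidazo[1,2-a]pyrimidin-2-yl)methanol | OC(c1cnc2ncccn12)c1nc2ncccn2c1I
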